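The numbers in the tables are calculated from invented constants, and the scatter is random.

The constants on hand before any rate is fitted are the charges and the gas saturation, and the north-east run, which is this same flask followed so far, supplies the readings:

- north-east: substrate 0.018 M; first nucleophile 1.2 equiv; gas 6.3 mM (held); the very flask that is asked about, followed so far
- flask: substrate 0.018 M; first nucleophile 1.20 equiv; gas 6.3 mM (held); time 15 d

north-east run (percent of the substrate charged)

| time / d | target / % | other capture product / % |
|---|---|---|
| 0.167 | 2.3 | 1.1 |
| 0.500 | 6.4 | 2.3 |
| 1.04 | 11.4 | 3.1 |
| 1.67 | 15.1 | 5.4 |
| 2.08 | 15.1 | 7.1 |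
| 2.50 | 14.6 | 9.3 |

(standard deviation of a reading: 1 percentage point)

- ratio of target to other capture product at 3.0 h
- ratio of target to other capture product at 15 d

- at the start none of the gas is in solution

If target and other capture product are two captures of one shared precursor, by first nucleophile and by dissolved gas, their ratio should follow the charge ratio, the charge of first nucleophile over the saturated gas, 3.43, as a selectivity factor times that ratio. The north-east reading at 1.04 d gives a ratio of 3.68, give or take 1.19, and this reckoning commits to that value for 3.0 h; the target readings stop rising near 15.1% while the other capture product climbs, so it offers no figure for 15 d.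

The forecast, “with the target as the kinetic product”, gave 3.8 at 3.0 h and 0.13 at 15 d.

In this flask the simulation gives a ratio of 4.78 at 3.0 h and 0.101 at 15 d.

    second nucleophile + target → over-reaction product (k = 3.36 M⁻¹ h⁻¹)
    second nucleophile + intermediate → other capture product (k = 436 M⁻¹ h⁻¹)
    substrate ⇌ intermediate (K = 0.00105, k = 0.0199 h⁻¹)
    gas ⇌ second nucleophile, rate k4*(csat - [second nucleophile]) (kL = 1.71 h⁻¹)
    first nucleophile + intermediate → target (k = 509 M⁻¹ h⁻¹)

In this flask at 15.0 d, with second nucleophile at 0.00629 M, the intermediate still goes to target 1.8 times as fast as to other capture product, which is the charge ratio times the 45% of first nucleophile left times the ratio 1.17 of the two capture constants, 1.79. Yet in this flask the target stands at 2.42% beside 24.0% of other capture product, and with second nucleophile at 6.3 mM the target's pseudo-first-order lifetime against it is 1.97 d, shorter than the 15 d of this flask.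

In the neighbour flask with 0.0045 M of substrate, the charge ratio is 0.857, a quarter of this flask's, which scales the early ratio to 1.19. The computed ratio there at 3.0 h is 1.20.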